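## Analysis of the target

The target is a (2S)-flavanone: benzene ring A is fused through C4a and C8a to the dihydropyranone ring C (O1, C2, C3, C4, ketone at C4), and the 4-hydroxyphenyl ring B sits on C2. Ring A carries a substituent on every carbon: hydroxyl at C5 (hydrogen-bonded to the C4 carbonyl), methoxy at C6 and C7, and prenyl at C8. C2 is the only stereocentre, so only its absolute configuration has to be set; reading the SMILES with H to the rear, O1 → ring B → C3 runs counter-clockwise, which is S. That centre is fragile, because it lies β to the C4 ketone and its oxygen O1 is a phenoxide leaving group: base, or hot acid, opens ring C to the 2'-hydroxychalcone and recloses it without facial preference. The prenyl group is the second sensitive site: its trisubstituted alkene does not tolerate electrophilic halogen or strong protic acid, and its CH2, both benzylic and allylic, is acidic towards alkyllithiums. The difficulty is therefore to assemble a hexasubstituted ring A with four different groups in fixed order and to deliver C2 enantiopure without exposing the C2–O1/C4=O pair to base. The strategy rests on the fact that O1 joins the stereocentre C2 to the aromatic carbon C8a: if ring C is closed by making O1–C8a on a substrate whose C2–O bond already exists and whose C4 is still a carbinol, the stereocentre is a spectator with no pathway to racemise.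

## Retrosynthetic reasoning

**16 ⇒ 15 ⇒ 14 (phenol unmasking).** The C5 hydroxyl is traced back to the methyl ether in 15. Of the three methoxy groups, only the one peri to the C4 carbonyl can be cleaved selectively, through a six-membered Lewis acid chelate. The 4'-hydroxyl is traced back to the methoxymethyl acetal in 14, which withstands enolates, carbonate and palladium and falls to dilute acid. The acetal goes first, because the Lewis acid of the demethylation would attack it anyway; this order gives one defined product per step.

**14 ⇒ 13 ⇒ 12 (oxidation level at C4).** The ketone is returned to the carbinol 13 and that to its silyl ether 12. Without a C4 carbonyl, C3 has no acidic hydrogen and ring C cannot open by retro-oxa-Michael or retro-aldol, so base is tolerated up to 13. The silyl group is there for the ring closure: a free hydroxyl on C4 would be a secondary benzylic alcohol ortho to the C8a–Br bond, a motif that palladium turns into a debrominated aryl ketone by β-hydride elimination. The configuration at C4 is irrelevant, since the oxidation erases it.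

**12 ⇒ 11 (O1–C8a, the key disconnection).** Ring C is opened at the aryl–oxygen bond, not at O1–C2 or C2–C3. The forward reaction then breaks only the O–H bond of the C2 carbinol, so the configuration set earlier is carried into the ring unchanged. The forward step has to insert a metal into a hindered, electron-rich aryl bromide and form the C–O bond faster than the secondary alkoxide loses hydride.

**11 ⇒ 10 (C2 stereocentre).** The C2 carbinol is traced back to the aryl ketone 10. An aryl/CH2 ketone is the ideal substrate for catalyst-controlled asymmetric transfer hydrogenation. The remote, racemic silyloxy centre should not influence the facial choice.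

**10 ⇒ 9 ⇒ 5 + 7 (C3–C4).** Cutting C3–C4 as an aldol between enolate 8 of methyl ketone 7 and aldehyde 5 puts the carbonyl on the ring B side, where it becomes the C2 carbinol, and the hydroxyl on C4. This is exactly the oxidation pattern the ring closure needs, and it joins two fragments of similar size. Ketone 7 comes from phenol 6 by acetal protection.

**5 ⇒ 3 + 4 (C8–prenyl).** The prenyl group is attached by cross-coupling of boronate 4 at an iodide, because iodide reacts ahead of the bromide that must survive for the ring closure. Bringing the alkene in last among the ring A substituents means that no electrophilic halogenation and no alkyllithium ever meets it.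

**3 ⇒ 2 ⇒ 1 (ring A substitution).** Iodine and the formyl group are traced back to electrophilic substitutions on 1, which already carries the bromine (future C8a) and the three methoxy groups. The two free positions of 1 are equivalent and both flank the bromine, so formylation can give only 2 and iodination of 2 can occur only at the last free carbon. Regiochemistry is settled by symmetry, not by directing-group competition.

## Alternatives that were turned down

**Alternative 1: ring A grown onto ring C by squarate ring expansion.** The disconnection removes ring A and traces it to dimethyl squarate A3 and a preformed, enantiopure 2-aryl-dihydropyran. In the forward key step the adduct A2 is heated. The 4-hydroxycyclobutenone opens to a dienylketene, the ketene carbon (C5) closes onto C4a of the dihydropyran, and tautomerisation gives the hydroquinone A1.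
- For: the route is convergent, the oxygen pattern of ring A is fixed by construction, and C2 is protected from racemisation in the same way as here (C4 carried as a silyl ether). On these points it is equal to the chosen route.
- Against: A1 has a hydroxyl at C8 where the target has carbon. The two hydroquinone hydroxyls must be told apart, and C8–O has to be converted into C8–prenyl (sulfonate, then cross-coupling) on an easily oxidised hydroquinone, most plausibly only after the C4 ketone is in place to tie up the 5-OH. The lithiated chiral dihydropyran also needs its own asymmetric synthesis.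
- Comparison: the step count is clearly higher. The chosen route buys the oxygenated ring and installs prenyl at a carbon–halogen bond instead of replacing an oxygen.

**Alternative 2: ring A written de novo by an allenyl cyclobutenone cascade.** Ring A is disconnected completely. In the forward key step, cyclobutenone A5 is warmed in wet solvent: electrocyclic opening gives an allenyl vinylketene, the ketene carbon (C8a) closes onto the central allene carbon (C4a), and water adds to the resulting ortho-quinone methide at C4 to give the salicyl alcohol A4.
- For: all six substituents of ring A, prenyl included, appear in one thermal step with unambiguous regiochemistry. On this point it is stronger than a sequence of aromatic substitutions.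
- Against: A4 contains neither ring C, ring B nor the stereocentre, so the real problem of the target, an enantiopure C2 next to O1 and C4, is left untouched. A5 is itself a multistep squarate derivative. From A4 one would arrive at a phenol analogue of aldehyde 5 and still need a ring C construction.
- Comparison: the chosen route accepts a conventional arene synthesis, made safe by the symmetry of 1, and spends its effort on the stereocentre.

**Alternative 3: C3–C4 formed by chelation-assisted enantioselective hydroacylation.** The disconnection is C3–C4 together with C2–H. In the forward key step, a chiral bisphosphine complex of monovalent rhodium activates the formyl C–H of aldehyde A7 and adds it across the 1-arylvinyl ether, hydride to C2 and acyl to C3, giving flavanone A6 directly.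
- For: ring C, the C4 ketone and the stereocentre are formed in one atom-economical step at the final oxidation level, with the 5-OH already free. In step economy this is stronger than the chosen route, which needs a protection, a deprotection and an oxidation around C4.
- Against: six-membered ring hydroacylation competes with decarbonylation of the acyl rhodium hydride. Hydride must be delivered to the more substituted, oxygen-bearing alkene carbon, and asymmetric induction at such a carbon rests on a ligand–substrate match for which there is little guidance. A7 is an acid-labile enol ether on a phenol flanked by formyl and prenyl and is itself hard to make.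
- Comparison: the chosen route sets C2 by a ketone reduction whose sense is predictable and closes the ring by a reaction with direct analogy on 3-(2-bromoaryl)-1-arylpropanols.

Key step: step 8

Assumption: the carbinol carbon that becomes C4 is formed without stereocontrol and is oxidised in step 10. Compounds 9 and 10 are therefore racemic, and 11, 12 and 13 are each a pair of epimers at that carbon with the ring B carbinol carbon (C2) uniformly S; their SMILES leave that centre open.

## Route

Step 1
Reactants: 1 5-bromo-1,2,3-trimethoxybenzene
Product: 2 6-bromo-2,3,4-trimethoxybenzaldehyde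
Conditions: Cl2CHOMe (1.3 equiv), TiCl4 (2.2 equiv), CH2Cl2, −10 → 0 °C; ice-water
Reagents that add atoms: dichloromethyl methyl ether, COC(Cl)Cl; water, O
Why: Rieche formylation; the two free positions of 1 are equivalent by symmetry and each is ortho to one methoxy group and para to another, so a single aldehyde should form with bromine already at the future C8a.

Step 2
Reactants: 2 6-bromo-2,3,4-trimethoxybenzaldehyde
Product: 3 2-bromo-3-iodo-4,5,6-trimethoxybenzaldehyde
Conditions: N-iodosuccinimide (1.2 equiv), CF3CO2H (0.5 equiv), MeCN, rt → 50 °C
Reagents that add atoms: N-iodosuccinimide, O=C1CCC(=O)N1I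
Why: Electrophilic aromatic iodination at the only remaining ring position, which is ortho and para to methoxy groups and meta to the formyl group.

Step 3
Reactants: 3 2-bromo-3-iodo-4,5,6-trimethoxybenzaldehyde; 4 prenylboronic acid pinacol ester
Product: 5 2-bromo-4,5,6-trimethoxy-3-(3-methylbut-2-en-1-yl)benzaldehyde
Conditions: Pd(dppf)Cl2 (5 mol%), CsF (3 equiv), THF, 60 °C
Reagents that add atoms: none
Why: Suzuki–Miyaura coupling; oxidative addition should prefer C–I over C–Br, and the allylpalladium intermediate equilibrates and reductively eliminates at its unhindered primary terminus to give the linear prenyl arene. Fluoride turns the boronate into a fluoroborate that transmetalates but no longer allylborates the hindered aldehyde.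

Step 4
Reactants: 6 4'-hydroxyacetophenone
Product: 7 1-[4-(methoxymethoxy)phenyl]ethan-1-one
Conditions: MeOCH2Cl (1.3 equiv), i-Pr2NEt (1.6 equiv), CH2Cl2, 0 °C → rt
Reagents that add atoms: chloromethyl methyl ether, COCCl
Why: O-Alkylation of the phenol to the methoxymethyl acetal, which is stable to the enolate, carbonate and palladium chemistry that follows.

Step 5
Reactants: 7 1-[4-(methoxymethoxy)phenyl]ethan-1-one; 5 2-bromo-4,5,6-trimethoxy-3-(3-methylbut-2-en-1-yl)benzaldehyde
Product: 9 racemic 3-[2-bromo-4,5,6-trimethoxy-3-(3-methylbut-2-en-1-yl)phenyl]-3-hydroxy-1-[4-(methoxymethoxy)phenyl]propan-1-one, via lithium 1-[4-(methoxymethoxy)phenyl]ethen-1-olate 8 (not isolated)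
Conditions: LiN(i-Pr)2 (1.1 equiv), THF, −78 °C; then 5, −78 °C; AcOH quench at −78 °C
Reagents that add atoms: none
Why: Directed aldol addition of a preformed lithium enolate to a non-enolisable aldehyde forms C3–C4; low temperature and a cold acidic quench should prevent reversal of the hindered aldolate. The new carbinol centre (future C4) is formed without control, which is acceptable.

Step 6
Reactants: 9 racemic β-hydroxy ketone
Product: 10 racemic 3-[2-bromo-4,5,6-trimethoxy-3-(3-methylbut-2-en-1-yl)phenyl]-3-[(tert-butyldimethylsilyl)oxy]-1-[4-(methoxymethoxy)phenyl]propan-1-one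
Conditions: t-BuMe2SiOTf (1.3 equiv), 2,6-lutidine (2 equiv), CH2Cl2, −78 °C
Reagents that add atoms: tert-butyldimethylsilyl trifluoromethanesulfonate, CC(C)(C)[Si](C)(C)OS(=O)(=O)C(F)(F)F
Why: Silylation of a hindered secondary alcohol with a silyl triflate and a non-nucleophilic base; at −78 °C the ketone should not be enol-silylated and the acetal should stay intact. The ether also removes the retro-aldol and dehydration pathways of 9.

Step 7
Reactants: 10 racemic β-silyloxy ketone
Product: 11 (1S)-3-[2-bromo-4,5,6-trimethoxy-3-(3-methylbut-2-en-1-yl)phenyl]-3-[(tert-butyldimethylsilyl)oxy]-1-[4-(methoxymethoxy)phenyl]propan-1-ol, both epimers at the silyloxy carbon (the 1-O-silyl ether of the (3S)-1,3-diol when numbered from the ring A end)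
Conditions: RuCl(p-cymene)[(S,S)-TsDPEN] (2 mol%), HCO2H/Et3N (5:2), CH2Cl2, 30 °C
Reagents that add atoms: none
Why: Noyori-type asymmetric transfer hydrogenation; the ruthenium hydride and the ligand N–H deliver hydride and proton through a six-membered transition state in which ring B lies under the η6-arene. With the (S,S)-ligand, aryl alkyl ketones give the (S)-carbinol, which here is the future C2 (O > ring B > CH2 > H, as in 1-phenylethanol); aryl bromide, alkene, silyl ether and acetal are inert.

Step 8
Reactants: 11 (1S)-bromoaryl carbinol, both epimers at the silyloxy carbon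
Product: 12 (2S)-4-[(tert-butyldimethylsilyl)oxy]-5,6,7-trimethoxy-2-[4-(methoxymethoxy)phenyl]-8-(3-methylbut-2-en-1-yl)chromane, both C4 epimers
Conditions: Pd(OAc)2 (5 mol%), 2-(di-tert-butylphosphino)-1,1'-binaphthyl (6 mol%), Cs2CO3 (1.5 equiv), toluene, 80 °C
Reagents that add atoms: none
Why: Zerovalent palladium carrying the bulky di-tert-butyl biarylphosphine inserts into the C8a–Br bond of 11; Cs2CO3 deprotonates the ring B carbinol, the alkoxide displaces bromide on palladium to give a seven-membered arylpalladium alkoxide, and C–O reductive elimination forms O1–C8a. The closest known reaction type is the palladium-catalysed intramolecular etherification (Buchwald–Hartwig C–O coupling) of 3-(2-bromoaryl)-1-arylpropan-1-ols to 2-arylchromans, which proceeds with retention. Ring C closes as a six-membered ring in a 6-exo sense, the oxygen attacking the aryl carbon whose leaving group lies outside the new ring. No stereocentre is created; C2 keeps its S configuration because only its O–H bond is broken, and with C4 at the carbinol level there is no enolisable carbonyl through which ring C could reopen. The selectivity required is etherification over β-hydride elimination from the secondary alkoxide, which the bulky electron-rich ligand and the two ortho substituents flanking palladium (the C8 prenyl group and the C4a side chain) should secure by accelerating reductive elimination. The second oxygen cannot interfere because it is silylated; as a free ortho-bromobenzylic alcohol it would chelate palladium in a five-membered ring and divert the catalyst into alcohol oxidation with loss of bromine. Acetal, silyl and methyl ethers are inert to carbonate in toluene, and the prenyl alkene is too substituted and badly placed for a Heck pathway.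

Step 9
Reactants: 12 (2S)-4-O-silyl flavan, both C4 epimers
Product: 13 (2S)-5,6,7-trimethoxy-2-[4-(methoxymethoxy)phenyl]-8-(3-methylbut-2-en-1-yl)chroman-4-ol, both C4 epimers, (2S,4S) and (2S,4R)
Conditions: Bu4NF (1.5 equiv), THF, 0 °C → rt
Reagents that add atoms: none
Why: Fluoride-induced desilylation; basic, non-acidic conditions are chosen because the free flavan-4-ol, activated by the 5- and 7-methoxy groups and O1, would ionise at C4 under acid. Base cannot harm C2 while C4 is a carbinol.

Step 10
Reactants: 13 (2S)-flavan-4-ol, both C4 epimers
Product: 14 (2S)-5,6,7-trimethoxy-2-[4-(methoxymethoxy)phenyl]-8-(3-methylbut-2-en-1-yl)chroman-4-one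
Conditions: Dess–Martin periodinane (1.3 equiv), NaHCO3 (5 equiv), CH2Cl2, 0 °C → rt
Reagents that add atoms: none
Why: Dess–Martin oxidation of the benzylic secondary alcohol, buffered so that acetic acid neither ionises C4 nor touches the acetal; both C4 epimers converge on one ketone. No base strong enough to enolise the new ketone is present, so C2 should be unaffected.

Step 11
Reactants: 14 (2S)-4'-O-methoxymethyl flavanone
Product: 15 (2S)-2-(4-hydroxyphenyl)-5,6,7-trimethoxy-8-(3-methylbut-2-en-1-yl)chroman-4-one
Conditions: conc. HCl (cat.), MeOH, 40 °C
Reagents that add atoms: none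
Why: Acid-catalysed transacetalisation of the aryl methoxymethyl ether to methanol; dilute acid at this temperature should neither add to the trisubstituted alkene nor open the flavanone, whose C2 is stable to acid but not to base.

Step 12
Reactants: 15 (2S)-4'-hydroxy-5,6,7-trimethoxy flavanone
Product: 16 (2S)-5-hydroxy-2-(4-hydroxyphenyl)-6,7-dimethoxy-8-(3-methylbut-2-en-1-yl)chroman-4-one (target, CNP0104932.1)
Conditions: BCl3 (2.5 equiv, 1 M in CH2Cl2), CH2Cl2, −78 → −10 °C; ice-water
Reagents that add atoms: none
Why: Chelation-controlled O-demethylation; BCl3 binds the C4 carbonyl and the peri 5-methoxy oxygen in a six-membered chelate and chloride removes that methyl group, while the 6- and 7-methoxy groups lack such a chelate and should survive at low temperature. No base is involved, so C2 should keep its configuration.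

## Compound list

1 | 5-bromo-1,2,3-trimethoxybenzene | COc1cc(Br)cc(OC)c1OC | starting material
2 | 6-bromo-2,3,4-trimethoxybenzaldehyde | COc1cc(Br)c(C=O)c(OC)c1OC | intermediate
3 | 2-bromo-3-iodo-4,5,6-trimethoxybenzaldehyde | COc1c(I)c(Br)c(C=O)c(OC)c1OC | intermediate
4 | prenylboronic acid pinacol ester, 4,4,5,5-tetramethyl-2-(3-methylbut-2-en-1-yl)-1,3,2-dioxaborolane | CC(C)=CCB1OC(C)(C)C(C)(C)O1 | starting material
5 | 2-bromo-4,5,6-trimethoxy-3-(3-methylbut-2-en-1-yl)benzaldehyde | COc1c(CC=C(C)C)c(Br)c(C=O)c(OC)c1OC | intermediate
6 | 4'-hydroxyacetophenone, 1-(4-hydroxyphenyl)ethan-1-one | CC(=O)c1ccc(O)cc1 | starting material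
7 | 1-[4-(methoxymethoxy)phenyl]ethan-1-one | CC(=O)c1ccc(OCOC)cc1 | intermediate
8 | lithium 1-[4-(methoxymethoxy)phenyl]ethen-1-olate (not isolated) | [Li+].[O-]C(=C)c1ccc(OCOC)cc1 | intermediate
9 | 3-[2-bromo-4,5,6-trimethoxy-3-(3-methylbut-2-en-1-yl)phenyl]-3-hydroxy-1-[4-(methoxymethoxy)phenyl]propan-1-one, racemic | COCOc1ccc(cc1)C(=O)CC(O)c1c(Br)c(CC=C(C)C)c(OC)c(OC)c1OC | intermediate
10 | 3-[2-bromo-4,5,6-trimethoxy-3-(3-methylbut-2-en-1-yl)phenyl]-3-[(tert-butyldimethylsilyl)oxy]-1-[4-(methoxymethoxy)phenyl]propan-1-one, racemic | COCOc1ccc(cc1)C(=O)CC(O[Si](C)(C)C(C)(C)C)c1c(Br)c(CC=C(C)C)c(OC)c(OC)c1OC | intermediate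
11 | (1S)-3-[2-bromo-4,5,6-trimethoxy-3-(3-methylbut-2-en-1-yl)phenyl]-3-[(tert-butyldimethylsilyl)oxy]-1-[4-(methoxymethoxy)phenyl]propan-1-ol, both epimers at the silyloxy carbon | O[C@H](c1ccc(OCOC)cc1)CC(O[Si](C)(C)C(C)(C)C)c1c(Br)c(CC=C(C)C)c(OC)c(OC)c1OC | intermediate
12 | (2S)-4-[(tert-butyldimethylsilyl)oxy]-5,6,7-trimethoxy-2-[4-(methoxymethoxy)phenyl]-8-(3-methylbut-2-en-1-yl)chromane, both C4 epimers | COc1c(OC)c2c(c(CC=C(C)C)c1OC)O[C@H](c1ccc(OCOC)cc1)CC2O[Si](C)(C)C(C)(C)C | intermediate
13 | (2S)-5,6,7-trimethoxy-2-[4-(methoxymethoxy)phenyl]-8-(3-methylbut-2-en-1-yl)chroman-4-ol, both C4 epimers | COc1c(OC)c2c(c(CC=C(C)C)c1OC)O[C@H](c1ccc(OCOC)cc1)CC2O | intermediate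
14 | (2S)-5,6,7-trimethoxy-2-[4-(methoxymethoxy)phenyl]-8-(3-methylbut-2-en-1-yl)chroman-4-one | COc1c(OC)c2c(c(CC=C(C)C)c1OC)O[C@H](c1ccc(OCOC)cc1)CC2=O | intermediate
15 | (2S)-2-(4-hydroxyphenyl)-5,6,7-trimethoxy-8-(3-methylbut-2-en-1-yl)chroman-4-one | COc1c(OC)c2c(c(CC=C(C)C)c1OC)O[C@H](c1ccc(O)cc1)CC2=O | intermediate
16 | (2S)-5-hydroxy-2-(4-hydroxyphenyl)-6,7-dimethoxy-8-(3-methylbut-2-en-1-yl)chroman-4-one | COc1c(O)c2c(c(CC=C(C)C)c1OC)O[C@H](c1ccc(O)cc1)CC2=O | target

## Step count and least certain steps

Total: 12 steps. Longest linear sequence: 11 steps (1 to 16 through steps 1–3 and 5–12); step 4 is a one-step side branch giving 7.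

**Step 8 (key step).** Two things may go wrong. Oxidative addition at the electron-rich C8a–Br bond, flanked on both sides, may be slow. The secondary benzylic alkoxide may also lose hydride at palladium, which would oxidise the C2 carbinol with hydrodebromination and, if reversible, could erode the configuration at C2. Within the same disconnection, the first recourse is a monovalent copper catalyst (CuI with 3,4,7,8-tetramethyl-1,10-phenanthroline, Cs2CO3, toluene, 110 °C), which has no facile β-hydride pathway. The fallback reverses the polarity of the ring closure and makes O1–C2 with inversion.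
- It sets out from 10: transfer hydrogenation with RuCl(p-cymene)[(R,R)-TsDPEN] under the conditions of step 7 should give the (1R)-bromoaryl carbinol F1.
- Miyaura borylation of the C8a–Br bond (B2pin2, Pd(OAc)2, SPhos, KOAc, dioxane, 90 °C; acetate leaves the alcohol un-ionised) should give the aryl pinacol boronate F2.
- Oxidation of the C–B bond (NaBO3·4H2O, THF/H2O, rt) should give the phenol F3.
- Mitsunobu cyclisation (PPh3, diisopropyl azodicarboxylate, THF, 0 °C) closes ring C with inversion, R to S, and returns to the route at 12.

**Step 3.** Site selectivity between C–I and the formyl-activated C–Br may be incomplete. Allyl transposition during transmetalation may give the 1,1-dimethylallyl isomer, and allylboration of the aldehyde may compete. The fallback replaces the cross-coupling by a halogen–metal exchange that distinguishes iodine from bromine reliably.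
- From 3, acetalisation (HC(OMe)3, p-TsOH cat., MeOH) should give the dimethyl acetal F4.
- Iodine–magnesium exchange (i-PrMgCl·LiCl, THF, −40 °C), transmetalation to copper (CuBr·SMe2) and alkylation with prenyl bromide at its primary carbon should give the prenylated acetal F5.
- Hydrolysis (1 M HCl, THF, rt) returns to the route at 5.

**Step 5.** Reversal of the aldol addition or dehydration to the enone may occur on warming or work-up, because the aldolate of the doubly ortho-substituted aldehyde is crowded. The fallback generates a zinc enolate under neutral conditions. From 7, enol silylation and bromination (LiN(i-Pr)2, Me3SiCl, THF, −78 °C; then N-bromosuccinimide, 0 °C) should give the α-bromo ketone F6. A Reformatsky-type addition to 5 (Zn dust activated with Me3SiCl, THF, 0 °C → rt) returns to the route at 9.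

**Step 12.** Hydrogen chloride liberated from the free 4'-phenol and BCl3 may add across the prenyl alkene. Demethylation may run on to the 6-methoxy group next to the new phenoxide, and Lewis acid activation of the carbonyl may open ring C and erode C2. The fallback reverses the order of the two deprotections and uses a neutral magnesium chelate with iodide as the dealkylating nucleophile, so that no hydrogen halide meets the alkene. From 14, MgI2·OEt2 (THF, 50 °C) should give the 5-hydroxy-4'-O-methoxymethyl flavanone F7, and acetal cleavage under the conditions of step 11 returns to the route at 16.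

## Further compounds

F1 | step 8 | (1R)-3-[2-bromo-4,5,6-trimethoxy-3-(3-methylbut-2-en-1-yl)phenyl]-3-[(tert-butyldimethylsilyl)oxy]-1-[4-(methoxymethoxy)phenyl]propan-1-ol, both epimers at the silyloxy carbon | O[C@@H](c1ccc(OCOC)cc1)CC(O[Si](C)(C)C(C)(C)C)c1c(Br)c(CC=C(C)C)c(OC)c(OC)c1OC
F2 | step 8 | (1R)-3-[(tert-butyldimethylsilyl)oxy]-1-[4-(methoxymethoxy)phenyl]-3-[2,3,4-trimethoxy-5-(3-methylbut-2-en-1-yl)-6-(4,4,5,5-tetramethyl-1,3,2-dioxaborolan-2-yl)phenyl]propan-1-ol, both epimers at the silyloxy carbon | O[C@@H](c1ccc(OCOC)cc1)CC(O[Si](C)(C)C(C)(C)C)c1c(B2OC(C)(C)C(C)(C)O2)c(CC=C(C)C)c(OC)c(OC)c1OC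
F3 | step 8 | 2-{(3R)-1-[(tert-butyldimethylsilyl)oxy]-3-hydroxy-3-[4-(methoxymethoxy)phenyl]propyl}-3,4,5-trimethoxy-6-(3-methylbut-2-en-1-yl)phenol, both epimers at the silyloxy carbon | O[C@@H](c1ccc(OCOC)cc1)CC(O[Si](C)(C)C(C)(C)C)c1c(O)c(CC=C(C)C)c(OC)c(OC)c1OC
F4 | step 3 | 2-bromo-1-(dimethoxymethyl)-3-iodo-4,5,6-trimethoxybenzene | COC(OC)c1c(Br)c(I)c(OC)c(OC)c1OC
F5 | step 3 | 2-bromo-1-(dimethoxymethyl)-4,5,6-trimethoxy-3-(3-methylbut-2-en-1-yl)benzene | COC(OC)c1c(Br)c(CC=C(C)C)c(OC)c(OC)c1OC
F6 | step 5 | 2-bromo-1-[4-(methoxymethoxy)phenyl]ethan-1-one | COCOc1ccc(cc1)C(=O)CBr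
F7 | step 12 | (2S)-5-hydroxy-6,7-dimethoxy-2-[4-(methoxymethoxy)phenyl]-8-(3-methylbut-2-en-1-yl)chroman-4-one | COc1c(O)c2c(c(CC=C(C)C)c1OC)O[C@H](c1ccc(OCOC)cc1)CC2=O
A1 | alternative 1 | (2S,4S)-4-[(tert-butyldimethylsilyl)oxy]-6,7-dimethoxy-2-{4-[(triisopropylsilyl)oxy]phenyl}chromane-5,8-diol | COc1c(O)c2c(c(O)c1OC)O[C@H](c1ccc(O[Si](C(C)C)(C(C)C)C(C)C)cc1)C[C@@H]2O[Si](C)(C)C(C)(C)C
A2 | alternative 1 | 4-hydroxy-2,3-dimethoxy-4-[(4S,6S)-4-[(tert-butyldimethylsilyl)oxy]-6-{4-[(triisopropylsilyl)oxy]phenyl}-5,6-dihydro-4H-pyran-2-yl]cyclobut-2-en-1-one, carbinol carbon unassigned | COC1=C(OC)C(O)(C2=C[C@@H](O[Si](C)(C)C(C)(C)C)C[C@@H](c3ccc(O[Si](C(C)C)(C(C)C)C(C)C)cc3)O2)C1=O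
A3 | alternative 1 | dimethyl squarate, 3,4-dimethoxycyclobut-3-ene-1,2-dione | COC1=C(OC)C(=O)C1=O
A4 | alternative 2 | 2-(hydroxymethyl)-3,4,5-trimethoxy-6-(3-methylbut-2-en-1-yl)phenol | COc1c(OC)c(OC)c(CO)c(O)c1CC=C(C)C
A5 | alternative 2 | 3,4-dimethoxy-4-(1-methoxypropa-1,2-dien-1-yl)-2-(3-methylbut-2-en-1-yl)cyclobut-2-en-1-one, racemic | COC(=C=C)C1(OC)C(OC)=C(CC=C(C)C)C1=O
A6 | alternative 3 | (2S)-2-{4-[(tert-butyldimethylsilyl)oxy]phenyl}-5-hydroxy-6,7-dimethoxy-8-(3-methylbut-2-en-1-yl)chroman-4-one | COc1c(O)c2c(c(CC=C(C)C)c1OC)O[C@H](c1ccc(O[Si](C)(C)C(C)(C)C)cc1)CC2=O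
A7 | alternative 3 | 2-({1-[4-[(tert-butyldimethylsilyl)oxy]phenyl]ethenyl}oxy)-6-hydroxy-4,5-dimethoxy-3-(3-methylbut-2-en-1-yl)benzaldehyde | COc1c(O)c(C=O)c(OC(=C)c2ccc(O[Si](C)(C)C(C)(C)C)cc2)c(CC=C(C)C)c1OC
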